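**Plan**

1. Skeleton and cuts: ring A is the cyclopentane C1–C5, ring B the cycloheptane C1, C10, C9, C8, C7, C6, C5 (daucane locants, C1 quaternary). Cut late to early: two acetates, the 8,9-epoxide, the angelate, C4–isopropyl; then C2–C3 and C1–C5 together; then C5=C6 (cross-metathesis), C1–C10 (aldol), C7–C8 (Stille).
2. Enabling feature: ring A carries oxygen on C4 between C3 and C5 (a latent 2-oxyallyl unit), O-6 is vicinal to C5 (a latent α,β-epoxy ketone), and O-2 sits next to quaternary C1 (a latent aldehyde enol ether). O-2 and O-10 are cis-1,3 across C1, so one silicon atom can tie them into a temporary six-membered ring.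
3. Forward order: the chain C3–C4–C5–C6–C7–C8=C9–C10–C1–C2 is built linearly. One operation then closes ring B (C1–C5) and ring A (C2–C3). Isopropyl, angelate, epoxide and acetates follow.
4. Stereochemistry: C10 comes from an auxiliary-controlled aldol. C5 and C6 come from a reagent-controlled epoxidation of an (E)-enone and invertive opening at C5. C1 and C2 are relayed from C10 through the silicon tether. C4 is set by addition anti to the angular methyl, and C8/C9 by hydroxyl-directed epoxidation.

Key step: step 10

Remark: the target is taken exactly as the given SMILES, a trans-fused daucane with 5α-H; α is the face opposite to the C1 methyl (C15), and C14 is the methyl on C8.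

**Route**

Step 1
Reactants: 1 but-2-yn-1-ol
Product: 3 (Z)-3-iodobut-2-en-1-ol, via alkenylalanate 2 (not isolated)
Conditions: NaAlH2(OCH2CH2OMe)2, THF, 0 °C to rt; then I2, −78 °C
Reagents that add atoms: iodine, II
Why: Hydroxyl-directed trans-hydroalumination of the propargylic alcohol should give a cyclic alkenylalanate whose C–Al bond is cleaved by iodine with retention, so iodine ends on C3 cis to CH2OH (Z).

Step 2
Reactants: 3 (Z)-3-iodobut-2-en-1-ol; 4 allyltributylstannane
Product: 5 (Z)-3-methylhexa-2,5-dien-1-ol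
Conditions: PdCl2(MeCN)2 (5 mol%), DMF, rt
Reagents that add atoms: none
Why: Stille coupling of the alkenyl iodide with the allylstannane should proceed with retention of alkene geometry and give the skipped (Z)-diene.

Step 3
Reactants: 5 (Z)-3-methylhexa-2,5-dien-1-ol
Product: 6 (Z)-3-methylhexa-2,5-dienal
Conditions: MnO2 (activated), CH2Cl2, rt
Reagents that add atoms: none
Why: Allylic oxidation with MnO2 under neutral conditions should give the enal without Z-to-E isomerisation or migration of the skipped diene.

Step 4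
Reactants: 7 (S)-4-benzyl-3-propanoyl-1,3-thiazolidine-2-thione; 6 (Z)-3-methylhexa-2,5-dienal
Product: 9 (S)-4-benzyl-3-[(2S,3R,4Z)-3-hydroxy-2,5-dimethylocta-4,7-dienoyl]-1,3-thiazolidine-2-thione, via titanium enolate 8 (not isolated)
Conditions: TiCl4, iPr2NEt, N-methyl-2-pyrrolidinone, CH2Cl2, 0 °C; then 6, −78 °C
Reagents that add atoms: none
Why: The Evans-syn titanium aldol of the N-acyl thiazolidinethione (chair transition state, benzyl group shielding one enolate face) should set C10 as R; the accompanying C1 centre is erased in step 6.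

Step 5
Reactants: 9 syn-aldol adduct
Product: 10 (2S,3R,4Z)-3-hydroxy-2,5-dimethylocta-4,7-dienal
Conditions: iBu2AlH (2.2 equiv), CH2Cl2, −78 °C
Reagents that add atoms: none
Why: Partial reduction of the activated N-acyl thiazolidinethione should stop at a hemithioaminal aluminate that releases the aldehyde on work-up, leaving C10 untouched.

Step 6
Reactants: 10 β-hydroxy aldehyde
Product: 11 (4R)-2,2-di-tert-butyl-5-methyl-4-[(1Z)-2-methylpenta-1,4-dien-1-yl]-4H-1,3,2-dioxasiline
Conditions: tBu2Si(OTf)2, Et3N, CH2Cl2, −78 to 0 °C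
Reagents that add atoms: di-tert-butylsilyl bis(trifluoromethanesulfonate), CC(C)(C)[Si](OS(=O)(=O)C(F)(F)F)(OS(=O)(=O)C(F)(F)F)C(C)(C)C
Why: Silylation of the C10 hydroxyl followed by intramolecular soft enolisation and O-silylation of the aldehyde (silyl triflate/amine enol silane formation) should close the six-membered ring, fixing the enol geometry and protecting O-2 and O-10 together.

Step 7
Reactants: 11 dioxasiline diene; 12 but-3-en-2-one
Product: 13 (3E,6Z)-7-[(4R)-2,2-di-tert-butyl-5-methyl-4H-1,3,2-dioxasilin-4-yl]-6-methylhepta-3,6-dien-2-one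
Conditions: second-generation Hoveyda–Grubbs catalyst RuCl2(H2IMes)(=CH-C6H4-2-OiPr) (5 mol%), CH2Cl2, 40 °C
Reagents that add atoms: none
Why: Olefin cross-metathesis of the terminal alkene with the electron-poor enone partner should give the (E)-enone, since the trisubstituted alkene and the hindered cyclic silyl enol ether are poor partners for the ruthenium carbene.

Step 8
Reactants: 13 dienone
Product: 14 1-[(2R,3S)-3-{(2Z)-3-[(4R)-2,2-di-tert-butyl-5-methyl-4H-1,3,2-dioxasilin-4-yl]-2-methylprop-2-en-1-yl}oxiran-2-yl]ethan-1-one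
Conditions: La(O-iPr)3, (S)-BINOL, Ph3As=O (10 mol% each), tBuOOH, 4 Å molecular sieves, THF, rt
Reagents that add atoms: tert-butyl hydroperoxide, CC(C)(C)OO
Why: Lanthanum–BINOL-catalysed asymmetric nucleophilic (Weitz–Scheffer-type) epoxidation of the (E)-enone is stereospecific for the trans epoxide and reagent-controlled in facial sense (the ligand antipode is chosen to deliver the 2R,3S oxirane), and the electron-rich alkenes do not react with a nucleophilic peroxide.

Step 9
Reactants: 14 epoxy ketone
Product: 16 triethylsilyl enol ether of 14 (epoxy enolsilane), via lithium enolate 15 (not isolated)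
Conditions: LiN(SiMe3)2, Et3SiCl, Et3N, THF, −78 °C
Reagents that add atoms: chlorotriethylsilane, CC[Si](Cl)(CC)CC
Why: Kinetic deprotonation of the methyl ketone, its only readily enolisable side, and O-silylation (silyl enol ether formation) should give the epoxy enolsilane with the epoxide intact.

Step 10
Reactants: 16 epoxy enolsilane
Product: 18 tricyclic silylene ketone, via oxocarbenium triflate 17 (not isolated)
Conditions: Et3SiOTf (10 mol%), CH2Cl2, −78 °C; Et3N quench
Reagents that add atoms: none
Why: Proposed new method: Et3SiOTf silylates the epoxide oxygen of 16, and the enol-ether carbon C1 attacks C5 from the backside (C5 is activated as a 2-siloxyallyl cation equivalent by the adjacent enol silane); this closes ring B and gives silyloxocarbenium ion 17, which C3 of the enol silane captures at C2 to close ring A and release Et3SiOTf, the closest known reactions being the silyl triflate-catalysed intramolecular (4+3) cycloadditions of epoxy enolsilanes with dienes and the (3+2) annulations of 2-siloxyallyl cations with enol silyl ethers. Ring B closes by a 7-endo-tet epoxide opening with C1 as an enol-exo nucleophile, and ring A by a 5-(enolendo)-exo-trig Mukaiyama-type addition to the oxocarbenium ion. C5 is set by inversion at the epoxide carbon, so the trans (2R,3S) oxirane gives H-5 cis to O-6 and trans to the C1 methyl; C1 is set by C10, because the tether can deliver C5 only to the dioxasiline face that carries C9; C2 is set by the cis fusion of ring A onto the silicon-containing ring, which keeps O-2 syn to O-10. The step needs attack at C5 and not C6, and by the enol ether and not the C8=C9 alkene: the first is secured by enol-silane stabilisation of positive charge at C5, the second by the higher nucleophilicity of a silyl enol ether and by the tether, which would otherwise demand eight- or nine-membered rings. The bulky tBu2Si group should shield the doubly allylic C10–O bond from silylation and ionisation.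

Step 11
Reactants: 18 tricyclic silylene ketone
Product: 19 4β-hydroxy-4α-isopropyl carbinol (6α-triethylsilyloxy, 2α,10α-silylene)
Conditions: iPrMgCl, CeCl3 (anhydrous), THF, −78 to −40 °C
Reagents that add atoms: isopropylmagnesium chloride, CC(C)[Mg]Cl
Why: Organocerium 1,2-addition should outpace enolisation, and attack on the cyclopentanone from the α face, anti to the angular C1 methyl that blocks the β face in a 1,3-diaxial sense, should give the 4β-ol.

Step 12
Reactants: 19 silyl-protected carbinol
Product: 20 4β,6α-diol (2α,10α-silylene retained)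
Conditions: pyridinium p-toluenesulfonate, MeOH/CH2Cl2, 0 °C
Reagents that add atoms: none
Why: Mild acid-catalysed methanolysis (selective desilylation) should cleave the secondary triethylsilyl ether while the hindered di-tert-butylsilylene and the tertiary alcohol survive.

Step 13
Reactants: 20 4β,6α-diol
Product: 21 6α-angelate (2α,10α-silylene retained)
Conditions: angelic acid, 2,4,6-Cl3C6H2COCl, Et3N, toluene, rt; then 20, toluene, 80 °C
Reagents that add atoms: angelic acid ((Z)-2-methylbut-2-enoic acid), C/C=C(/C)C(=O)O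
Why: Yamaguchi-type mixed-anhydride esterification run without a nucleophilic amine catalyst should acylate the secondary C6 hydroxyl (the tertiary C4 hydroxyl is inert) and avoid the conjugate addition–elimination path that isomerises angelate to tiglate.

Step 14
Reactants: 21 silylene angelate
Product: 22 2α,10α-diol 6α-angelate
Conditions: HF·pyridine, pyridine, THF, 0 °C to rt
Reagents that add atoms: none
Why: Fluoride-induced cleavage of the silylene (Si–F bond formation) should release the cis-2,10-diol without touching the ester or the ring alkene.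

Step 15
Reactants: 22 2α,10α-diol 6α-angelate
Product: 23 8α,9α-epoxy-2α,10α-diol 6α-angelate
Conditions: VO(acac)2 (5 mol%), tBuOOH, CH2Cl2, 0 °C to rt
Reagents that add atoms: tert-butyl hydroperoxide, CC(C)(C)OO
Why: Vanadium-catalysed hydroxyl-directed epoxidation should deliver oxygen to the C8=C9 face syn to the allylic C10 hydroxyl (α face, cis epoxy alcohol) and leave the electron-poor angelate alkene alone.

Step 16
Reactants: 23 epoxy diol
Product: 24 CNP0170993.1 (target)
Conditions: Ac2O, DMAP, pyridine, CH2Cl2, rt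
Reagents that add atoms: acetic anhydride, CC(=O)OC(C)=O
Why: DMAP-catalysed acetylation should esterify the two secondary hydroxyls, while the hindered tertiary C4 hydroxyl stays free under controlled stoichiometry.

**Compound list**

1 | but-2-yn-1-ol | CC#CCO | starting material
2 | sodium 2,2-bis(2-methoxyethoxy)-3-methyl-2,5-dihydro-1,2-oxaaluminol-2-uide (cyclic alkenylalanate) | CC1=CCO[Al-]1(OCCOC)OCCOC.[Na+] | intermediate
3 | (Z)-3-iodobut-2-en-1-ol | C/C(I)=C/CO | intermediate
4 | allyltributylstannane | C=CC[Sn](CCCC)(CCCC)CCCC | starting material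
5 | (Z)-3-methylhexa-2,5-dien-1-ol | C=CC/C(C)=C\CO | intermediate
6 | (Z)-3-methylhexa-2,5-dienal | C=CC/C(C)=C\C=O | intermediate
7 | (S)-4-benzyl-3-propanoyl-1,3-thiazolidine-2-thione | CCC(=O)N1[C@@H](Cc2ccccc2)CSC1=S | starting material
8 | trichlorotitanium (Z)-enolate of 7 | C/C=C(\O[Ti](Cl)(Cl)Cl)N1[C@@H](Cc2ccccc2)CSC1=S | intermediate
9 | (S)-4-benzyl-3-[(2S,3R,4Z)-3-hydroxy-2,5-dimethylocta-4,7-dienoyl]-1,3-thiazolidine-2-thione | C=CC/C(C)=C\[C@@H](O)[C@H](C)C(=O)N1[C@@H](Cc2ccccc2)CSC1=S | intermediate
10 | (2S,3R,4Z)-3-hydroxy-2,5-dimethylocta-4,7-dienal | C=CC/C(C)=C\[C@@H](O)[C@H](C)C=O | intermediate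
11 | (4R)-2,2-di-tert-butyl-5-methyl-4-[(1Z)-2-methylpenta-1,4-dien-1-yl]-4H-1,3,2-dioxasiline | C=CC/C(C)=C\[C@H]1O[Si](C(C)(C)C)(C(C)(C)C)OC=C1C | intermediate
12 | but-3-en-2-one (methyl vinyl ketone) | CC(=O)C=C | starting material
13 | (3E,6Z)-7-[(4R)-2,2-di-tert-butyl-5-methyl-4H-1,3,2-dioxasilin-4-yl]-6-methylhepta-3,6-dien-2-one | CC(=O)/C=C/C/C(C)=C\[C@H]1O[Si](C(C)(C)C)(C(C)(C)C)OC=C1C | intermediate
14 | 1-[(2R,3S)-3-{(2Z)-3-[(4R)-2,2-di-tert-butyl-5-methyl-4H-1,3,2-dioxasilin-4-yl]-2-methylprop-2-en-1-yl}oxiran-2-yl]ethan-1-one | CC(=O)[C@@H]1O[C@H]1C/C(C)=C\[C@H]2O[Si](C(C)(C)C)(C(C)(C)C)OC=C2C | intermediate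
15 | lithium enolate of 14 (methyl side) | C=C(O[Li])[C@@H]1O[C@H]1C/C(C)=C\[C@H]2O[Si](C(C)(C)C)(C(C)(C)C)OC=C2C | intermediate
16 | triethyl({1-[(2R,3S)-3-{(2Z)-3-[(4R)-2,2-di-tert-butyl-5-methyl-4H-1,3,2-dioxasilin-4-yl]-2-methylprop-2-en-1-yl}oxiran-2-yl]ethenyl}oxy)silane | C=C(O[Si](CC)(CC)CC)[C@@H]1O[C@H]1C/C(C)=C\[C@H]2O[Si](C(C)(C)C)(C(C)(C)C)OC=C2C | intermediate
17 | ring-B-closed silyloxocarbenium triflate (C1–C5 bond formed; 6α-OSiEt3; C5 bears the 1-(triethylsilyloxy)vinyl group; C2=O+ within the silicon ring) | CC[Si](CC)(CC)O[C@H]1CC(C)=C[C@H]2O[Si](C(C)(C)C)(C(C)(C)C)[O+]=C[C@@]2(C)[C@@H]1C(=C)O[Si](CC)(CC)CC.[O-]S(=O)(=O)C(F)(F)F | intermediate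
18 | trans-fused bicyclo[5.3.0]dec-8-en-4-one (target locants): 1β,8-dimethyl, 5α-H, 6α-triethylsilyloxy, O-2α and O-10α bridged by tBu2Si | CC[Si](CC)(CC)O[C@H]1CC(C)=C[C@@H](O[Si]3(C(C)(C)C)C(C)(C)C)[C@@]2(C)[C@@H](O3)CC(=O)[C@H]12 | intermediate
19 | 6α-triethylsilyloxy-2α,10α-(di-tert-butylsilanediyldioxy)dauc-8-en-4β-ol (4α-isopropyl, 5α-H) | CC[Si](CC)(CC)O[C@H]1CC(C)=C[C@@H](O[Si]3(C(C)(C)C)C(C)(C)C)[C@@]2(C)[C@@H](O3)C[C@@](O)(C(C)C)[C@H]12 | intermediate
20 | 2α,10α-(di-tert-butylsilanediyldioxy)dauc-8-ene-4β,6α-diol | O[C@H]1CC(C)=C[C@@H](O[Si]3(C(C)(C)C)C(C)(C)C)[C@@]2(C)[C@@H](O3)C[C@@](O)(C(C)C)[C@H]12 | intermediate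
21 | 6α-angeloyloxy-2α,10α-(di-tert-butylsilanediyldioxy)dauc-8-en-4β-ol | C/C=C(/C)C(=O)O[C@H]1CC(C)=C[C@@H](O[Si]3(C(C)(C)C)C(C)(C)C)[C@@]2(C)[C@@H](O3)C[C@@](O)(C(C)C)[C@H]12 | intermediate
22 | 6α-angeloyloxydauc-8-ene-2α,4β,10α-triol | C/C=C(/C)C(=O)O[C@H]1CC(C)=C[C@@H](O)[C@@]2(C)[C@@H](O)C[C@@](O)(C(C)C)[C@H]12 | intermediate
23 | 6α-angeloyloxy-8α,9α-epoxydaucane-2α,4β,10α-triol | C/C=C(/C)C(=O)O[C@H]1C[C@@]2(C)O[C@H]2[C@@H](O)[C@@]2(C)[C@@H](O)C[C@@](O)(C(C)C)[C@H]12 | intermediate
24 | CNP0170993.1: 2α,10α-diacetoxy-6α-angeloyloxy-8α,9α-epoxydaucan-4β-ol | C/C=C(/C)C(=O)O[C@H]1C[C@@]2(C)O[C@H]2[C@@H](OC(C)=O)[C@@]2(C)[C@@H](OC(C)=O)C[C@@](O)(C(C)C)[C@H]12 | target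

**Totals and risks**

Total step count: 16. Longest linear sequence: 16 steps, from but-2-yn-1-ol 1.

Steps most likely to fail:

Step 10 (key step). The silyl group may leave the oxocarbenium ion before the second C–C bond forms, the doubly allylic C10–O bond may ionise, or the epoxide may open without C–C bond formation. The fallback is stepwise, uses enolate alkylation and aldol chemistry, sets out from epoxy ketone 14 and comes back at ketone 18. Opening of 14 with MgBr2·OEt2 (bromide attack at C5 with inversion) would give the anti α-bromo-β-hydroxy ketone F1, which Et3SiCl and imidazole convert into the triethylsilyl ether F2. Fluoride (Bu4N[Ph3SiF2], catalytic Bu4NI, THF) would open the dioxasiline at silicon and release the aldehyde enolate, which alkylates the α-halo ketone intramolecularly (enolate SN2 alkylation). Halide exchange makes the C5 halide configurationally labile, so ring closure can drain the mixture through the diastereomer that cyclises, and C5 stays epimerisable through the C4 enolate afterwards. This would give the cycloheptene keto aldehyde F3, which carries a di-tert-butylfluorosilyl ether on O-10. LiN(SiMe3)2 would then form the kinetic methyl-ketone enolate for an intramolecular aldol addition to the non-enolisable aldehyde. The C2 alkoxide displaces fluoride from silicon and re-forms the silylene, which traps the cis-2,10 arrangement and returns 18.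

Step 11. The hindered ketone may enolise with β-elimination of a silyloxy group, the isopropyl reagent may reduce it by β-hydride transfer, or facial selectivity may erode. The fallback sets out from 18 and comes back at 19. 2-Propenylmagnesium bromide with CeCl3, an sp2 nucleophile without β-hydrogens, should add from the same α face to give the isopropenyl carbinol F4. Hydrogenation with H2 and RhCl(PPh3)3 should then saturate the 1,1-disubstituted alkene selectively and leave the trisubstituted ring alkene.

Step 13. Acylation of the hindered C6 hydroxyl may be slow and accompanied by Z-to-E isomerisation of the 2-methylbut-2-enoyl unit. The fallback sets out from 20 and comes back at 21. Esterification with 2-[bis(2,2,2-trifluoroethoxy)phosphoryl]propanoic acid (DCC, DMAP) would give the phosphonate ester F5, a mixture of epimers at the phosphonate carbon. Still–Gennari olefination with acetaldehyde (KN(SiMe3)2, 18-crown-6, THF, −78 °C) would then build the (Z)-alkene of the angelate on the substrate.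

Further compounds
F1 | step 10 | (3S,4S,6Z)-3-bromo-7-[(4R)-2,2-di-tert-butyl-5-methyl-4H-1,3,2-dioxasilin-4-yl]-4-hydroxy-6-methylhept-6-en-2-one | CC(=O)[C@@H](Br)[C@@H](O)C/C(C)=C\[C@H]1O[Si](C(C)(C)C)(C(C)(C)C)OC=C1C
F2 | step 10 | triethylsilyl ether of F1 | CC(=O)[C@@H](Br)[C@@H](O[Si](CC)(CC)CC)C/C(C)=C\[C@H]1O[Si](C(C)(C)C)(C(C)(C)C)OC=C1C
F3 | step 10 | cyclohept-3-ene keto aldehyde: C1 formyl and methyl, C5 acetyl, 6α-triethylsilyloxy, 10α-(di-tert-butylfluorosilyl)oxy (target locants) | CC[Si](CC)(CC)O[C@H]1CC(C)=C[C@@H](O[Si](F)(C(C)(C)C)C(C)(C)C)[C@@](C)(C=O)[C@@H]1C(C)=O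
F4 | step 11 | 4α-(prop-1-en-2-yl) analogue of 19 (4β-ol) | CC[Si](CC)(CC)O[C@H]1CC(C)=C[C@@H](O[Si]3(C(C)(C)C)C(C)(C)C)[C@@]2(C)[C@@H](O3)C[C@@](O)(C(C)=C)[C@H]12
F5 | step 13 | 6α-{2-[bis(2,2,2-trifluoroethoxy)phosphoryl]propanoyloxy} ester of 20 | CC(C(=O)O[C@H]1CC(C)=C[C@@H](O[Si]3(C(C)(C)C)C(C)(C)C)[C@@]2(C)[C@@H](O3)C[C@@](O)(C(C)C)[C@H]12)P(=O)(OCC(F)(F)F)OCC(F)(F)F
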